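**Retrosynthetic overview**

1. Last bond C5–C6: ring B is closed on the dearomatised acylphloroglucinol by ferrocene-mediated anodic oxidation of the enolised triketone. The C5 radical adds 6-endo to the alkene CH2 (C6), and the C7 radical is quenched by hydrogen-atom transfer.
2. Feature used: in ring B, C6, C7 (with its prenyl) and C8 (with its two methyls) form a second, hidden ten-carbon unit of the lavandulyl type. As a side chain CMe2–C(=CH2)–CH2CH=CMe2 on C1, it holds the alkene carbon C6 beside the enol carbon C5 of ring A.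
3. C1–C8 bond and quaternary C1: Claisen shift of the O2 ether of 5-methyl-2-(propan-2-ylidene)hex-4-en-1-ol on the hexasubstituted arene. The two C1 epimers are diastereomers (lavandulyl centre) and are separated.
4. Arene from phloroglucinol tris-MOM ether: lavandulyl at C5 (Negishi, from (R)-lavandulol), aroyl at C3 (aryllithium plus nitrile), ether on the less hindered chelated hydroxyl (O2), prenyl at C1 last.
5. Ring order: ring A is the phloroglucinol ring, dearomatised in the Claisen step; ring B is formed last.

Key step: step 15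

Remark (assumptions): lavandulyl = 5-methyl-2-(prop-1-en-2-yl)hex-4-en-1-yl; ring atoms and their oxygens carry the target numbering throughout (C1 prenyl bridgehead, C2–C4 trione bridge with the aroyl group on C3, C5 lavandulyl bridgehead, C6 CH2, C7 CH-prenyl, C8 CMe2, C9 bridging ketone); enolised triketones are drawn as one tautomer; no catalyst control over C1 is assumed in the Claisen step, and the wanted epimer is taken by separation of diastereomers.

**Route**

Step 1
Reactants: 1 phloroglucinol
Product: 2 1,3,5-tris(methoxymethoxy)benzene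
Conditions: NaH (3.3 equiv), MOMCl (3.3 equiv), DMF, 0 °C to rt
Reagents that add atoms: chloromethyl methyl ether, COCCl
Why: Williamson-type O-alkylation of the phenoxides with a hard electrophile gives the tris-acetal, which masks the phenols and later directs lithiation.

Step 2
Reactants: 2 1,3,5-tris(methoxymethoxy)benzene
Product: 4 2-iodo-1,3,5-tris(methoxymethoxy)benzene, via 2-lithio-1,3,5-tris(methoxymethoxy)benzene 3 (not isolated)
Conditions: n-BuLi (1.1 equiv), THF, 0 °C; then I2, −78 °C to rt
Reagents that add atoms: iodine, [I][I]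
Why: Directed ortho-metalation between two acetal oxygens (the three ring positions are equivalent) followed by iodine quench gives a single mono-iodide.

Step 3
Reactants: 5 (R)-lavandulol
Product: 6 (R)-lavandulyl iodide [(3R)-3-(iodomethyl)-2,6-dimethylhepta-1,5-diene]
Conditions: PPh3, I2, imidazole, CH2Cl2, 0 °C
Reagents that add atoms: iodine, [I][I]
Why: Appel iodination of the primary alcohol; the neighbouring stereocentre takes no part and is retained.

Step 4
Reactants: 6 (R)-lavandulyl iodide; 4 2-iodo-1,3,5-tris(methoxymethoxy)benzene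
Product: 8 1,3,5-tris(methoxymethoxy)-2-[(2S)-lavandulyl]benzene, via (R)-lavandulylzinc iodide 7 (not isolated)
Conditions: Zn dust (activated with TMSCl/1,2-dibromoethane), LiCl, THF, 40 °C; then 4, Pd(OAc)2 (3 mol%), SPhos (6 mol%), THF, 50 °C
Reagents that add atoms: none
Why: Zinc insertion into the primary C–I bond and Negishi coupling with the hindered aryl iodide, the biaryl phosphine making reductive elimination faster than β-hydride elimination; the stereocentre is β to the metal and keeps its arrangement (the descriptor changes from R to S by priority only).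

Step 5
Reactants: 9 3-hydroxybenzonitrile
Product: 10 3-[(triisopropylsilyl)oxy]benzonitrile
Conditions: TIPSCl, imidazole, DMF, rt
Reagents that add atoms: chlorotriisopropylsilane, CC(C)[Si](Cl)(C(C)C)C(C)C
Why: O-silylation of the phenol gives an aryl silyl ether that tolerates the aryllithium and the later acid, and keeps this hydroxyl out of the etherification in step 11.

Step 6
Reactants: 8 1,3,5-tris(methoxymethoxy)-2-[(2S)-lavandulyl]benzene; 10 3-[(triisopropylsilyl)oxy]benzonitrile
Product: 13 {2,4,6-trihydroxy-3-[(2S)-lavandulyl]phenyl}{3-[(triisopropylsilyl)oxy]phenyl}methanone, via aryllithium 11 (not isolated), via ketimine 12 (not isolated)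
Conditions: n-BuLi (1.1 equiv), THF, 0 °C; 10, −78 °C to rt; then 2 M HCl, MeOH/THF, 40 °C
Reagents that add atoms: water, O
Why: Directed ortho-metalation between two acetal oxygens (the two free ring positions are equivalent), addition of the aryllithium to the nitrile and acid hydrolysis of the ketimine give the diaryl ketone, and the same acidic methanol cleaves the three acetals while the aryl silyl ether should survive.

Step 7
Reactants: 13 {2,4,6-trihydroxy-3-[(2S)-lavandulyl]phenyl}{3-[(triisopropylsilyl)oxy]phenyl}methanone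
Product: 14 {2,6-dihydroxy-3-[(2S)-lavandulyl]-4-[(triisopropylsilyl)oxy]phenyl}{3-[(triisopropylsilyl)oxy]phenyl}methanone
Conditions: TIPSCl (1.05 equiv), imidazole, CH2Cl2/DMF, 0 °C
Reagents that add atoms: chlorotriisopropylsilane, CC(C)[Si](Cl)(C(C)C)C(C)C
Why: The hydroxyl para to the carbonyl (O9) is the most acidic and is not hydrogen-bonded, so one equivalent of silyl chloride should silylate it in preference to the two chelated ortho hydroxyls (selective O-silylation).

Step 8
Reactants: 15 ethyl 3-methylbut-2-enoate; 16 prenyl bromide (1-bromo-3-methylbut-2-ene)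
Product: 18 ethyl 5-methyl-2-(prop-1-en-2-yl)hex-4-enoate (racemic), via lithium dienolate 17 (not isolated)
Conditions: LiN(i-Pr)2, THF/DMPU, −78 °C; then 16, −78 to 0 °C
Reagents that add atoms: none
Why: The lithium dienolate of the unsaturated ester is alkylated at its α-carbon (deconjugative alkylation); the stereocentre formed is removed in the next step.

Step 9
Reactants: 18 ethyl 5-methyl-2-(prop-1-en-2-yl)hex-4-enoate
Product: 19 ethyl 5-methyl-2-(propan-2-ylidene)hex-4-enoate
Conditions: NaOEt (0.3 equiv), EtOH, reflux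
Reagents that add atoms: none
Why: Base-mediated prototropic shift moves the 1,1-disubstituted alkene into conjugation as the tetrasubstituted isopropylidene ester, which should be the thermodynamically preferred isomer.

Step 10
Reactants: 19 ethyl 5-methyl-2-(propan-2-ylidene)hex-4-enoate
Product: 20 5-methyl-2-(propan-2-ylidene)hex-4-en-1-ol
Conditions: i-Bu2AlH (2.2 equiv), CH2Cl2, −78 to 0 °C; aqueous potassium sodium tartrate
Reagents that add atoms: none
Why: 1,2-Reduction of the unsaturated ester by the aluminium hydride gives the allylic alcohol without touching the alkenes.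

Step 11
Reactants: 14 {2,6-dihydroxy-3-[(2S)-lavandulyl]-4-[(triisopropylsilyl)oxy]phenyl}{3-[(triisopropylsilyl)oxy]phenyl}methanone; 20 5-methyl-2-(propan-2-ylidene)hex-4-en-1-ol
Product: 21 {2-hydroxy-3-[(2S)-lavandulyl]-6-{[5-methyl-2-(propan-2-ylidene)hex-4-en-1-yl]oxy}-4-[(triisopropylsilyl)oxy]phenyl}{3-[(triisopropylsilyl)oxy]phenyl}methanone
Conditions: PPh3, diisopropyl azodicarboxylate, THF, 0 °C to rt
Reagents that add atoms: none
Why: Mitsunobu etherification should take place at the chelated hydroxyl flanked by the free ring CH (O2) and not at the one shielded by the β-branched lavandulyl group (O4), while O9 is blocked, which places the allylic ether between C1 and the aroyl-bearing C3.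

Step 12
Reactants: 21 {2-hydroxy-3-[(2S)-lavandulyl]-6-{[5-methyl-2-(propan-2-ylidene)hex-4-en-1-yl]oxy}-4-[(triisopropylsilyl)oxy]phenyl}{3-[(triisopropylsilyl)oxy]phenyl}methanone
Product: 22 {2,4-dihydroxy-3-[(2S)-lavandulyl]-6-{[5-methyl-2-(propan-2-ylidene)hex-4-en-1-yl]oxy}phenyl}(3-hydroxyphenyl)methanone
Conditions: n-Bu4NF (2.2 equiv), AcOH (2.2 equiv), THF, 0 °C to rt
Reagents that add atoms: none
Why: Fluoride cleaves both aryl silyl ethers (desilylation) and leaves the allylic aryl ether and the alkenes untouched, with acetic acid buffering the phenoxides.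

Step 13
Reactants: 22 {2,4-dihydroxy-3-[(2S)-lavandulyl]-6-{[5-methyl-2-(propan-2-ylidene)hex-4-en-1-yl]oxy}phenyl}(3-hydroxyphenyl)methanone; 16 prenyl bromide
Product: 23 {2,4-dihydroxy-3-[(2S)-lavandulyl]-5-(3-methylbut-2-en-1-yl)-6-{[5-methyl-2-(propan-2-ylidene)hex-4-en-1-yl]oxy}phenyl}(3-hydroxyphenyl)methanone
Conditions: DBU (1.1 equiv), 16 (1.1 equiv), THF, 0 °C to rt
Reagents that add atoms: none
Why: One equivalent of base ionises the most acidic hydroxyl (O9, para to the carbonyl) and the ambident phenoxide is C-alkylated at its only unsubstituted ortho carbon, C1, with rearomatisation (C-prenylation of an acylphloroglucinol).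

Step 14
Reactants: 23 {2,4-dihydroxy-3-[(2S)-lavandulyl]-5-(3-methylbut-2-en-1-yl)-6-{[5-methyl-2-(propan-2-ylidene)hex-4-en-1-yl]oxy}phenyl}(3-hydroxyphenyl)methanone
Product: 24 (6R)-6-(2,6-dimethyl-3-methylidenehept-5-en-2-yl)-3,5-dihydroxy-2-(3-hydroxybenzoyl)-6-(3-methylbut-2-en-1-yl)-4-[(2S)-lavandulyl]cyclohexa-2,4-dien-1-one
Conditions: Eu(fod)3 (10 mol%; fod = 6,6,7,7,8,8,8-heptafluoro-2,2-dimethyloctane-3,5-dionate), CHCl3, 50 °C; then preparative HPLC on a chiral stationary phase
Reagents that add atoms: none
Why: Aromatic Claisen rearrangement with a mild oxophilic lanthanide chelated between ether oxygen and aroyl carbonyl: C1 is the only ortho carbon that can accept the allyl terminus (the other carries the aroyl group), the chair [3,3] shift joins C1 to the CMe2 terminus at a temperature below that of a following Cope shift, and the dienone is held as the enolised triketone; C1 arises in both configurations, and the (6R) epimer is separated from its diastereomer and assigned by correlation after step 15.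

Step 15
Reactants: 24 (6R)-6-(2,6-dimethyl-3-methylidenehept-5-en-2-yl)-3,5-dihydroxy-2-(3-hydroxybenzoyl)-6-(3-methylbut-2-en-1-yl)-4-[(2S)-lavandulyl]cyclohexa-2,4-dien-1-one
Product: 25 (1R,5R,7R)-4-hydroxy-3-(3-hydroxybenzoyl)-8,8-dimethyl-1,7-bis(3-methylbut-2-en-1-yl)-5-[(2S)-5-methyl-2-(prop-1-en-2-yl)hex-4-en-1-yl]bicyclo[3.3.1]non-3-ene-2,9-dione (target CNP0103487.1)
Conditions: Fe(C5H5)2 (20 mol%), 1,4-cyclohexadiene (20 equiv), NaHCO3 (0.3 equiv), n-Bu4NBF4 (0.1 M), THF/MeOH 5:1, undivided cell, reticulated vitreous carbon anode, Pt cathode, constant current (5 mA), 40 °C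
Reagents that add atoms: none
Why: Proposed new method: ferrocenium (the mediator in its trivalent-iron form, regenerated at the anode) takes one electron from the enolate of the triketone, and the resulting radical, which carries spin at C5, adds to the unsubstituted alkene carbon C6 held above it by the quaternary C1 and C8, so that ring B closes in the 6-endo-trig mode and leaves a tertiary radical at C7; this radical takes a hydrogen atom from 1,4-cyclohexadiene, whose dienyl radical is oxidised to benzene while protons are reduced at the cathode. The closest known reaction types are ferrocene-mediated anodic radical cyclisations terminated by 1,4-cyclohexadiene, oxidative 6-endo cyclisations of unsaturated 1,3-dicarbonyls with Mn(OAc)3 and oxidative radical cyclisations of dearomatised acylphloroglucinols onto prenyl groups, none of which joins an enol carbon to a 1,1-disubstituted alkene on this scaffold with reductive termination. C5 can bond only on the face of ring A that carries the C8 chain, so its configuration is fixed by C1 through the one-carbon bridge C9, and C7 is set by hydrogen transfer to the convex exo face of the new bicycle (the endo face is covered by the C2–C4 bridge and its aroyl group), which leaves the C7 prenyl group endo, on the side of ring A. The step needs attack at C6 rather than 5-exo attack of C5 on the C1 prenyl group or on the prenyl arm of the lavandulyl chain; the carbonyl C9 inside the forming ring, the 1,1-disubstitution of the alkene (open CH2 terminus, tertiary radical) and the gem-dimethyl group at C8 favour the 6-endo path. It also needs bonding at C5 and not at the aroyl-bearing C3, which is more hindered and would give a non-enolisable trione, and hydrogen transfer faster than oxidation of the C7 radical, which the large excess of the diene and the low stationary concentration of ferrocenium are meant to secure.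

**Compound list**

1 | phloroglucinol | Oc1cc(O)cc(O)c1 | starting material
2 | 1,3,5-tris(methoxymethoxy)benzene | COCOc1cc(OCOC)cc(OCOC)c1 | intermediate
3 | 2-lithio-1,3,5-tris(methoxymethoxy)benzene | COCOc1cc(OCOC)c([Li])c(OCOC)c1 | intermediate
4 | 2-iodo-1,3,5-tris(methoxymethoxy)benzene | COCOc1cc(OCOC)c(I)c(OCOC)c1 | intermediate
5 | (R)-lavandulol, (2R)-5-methyl-2-(prop-1-en-2-yl)hex-4-en-1-ol | C=C(C)[C@@H](CC=C(C)C)CO | starting material
6 | (R)-lavandulyl iodide, (3R)-3-(iodomethyl)-2,6-dimethylhepta-1,5-diene | C=C(C)[C@@H](CC=C(C)C)CI | intermediate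
7 | (R)-lavandulylzinc iodide | C=C(C)[C@@H](CC=C(C)C)C[Zn]I | intermediate
8 | 1,3,5-tris(methoxymethoxy)-2-[(2S)-lavandulyl]benzene | C=C(C)[C@@H](CC=C(C)C)Cc1c(OCOC)cc(OCOC)cc1OCOC | intermediate
9 | 3-hydroxybenzonitrile | N#Cc1cccc(O)c1 | starting material
10 | 3-[(triisopropylsilyl)oxy]benzonitrile | CC(C)[Si](Oc1cccc(C#N)c1)(C(C)C)C(C)C | intermediate
11 | 2,4,6-tris(methoxymethoxy)-3-[(2S)-lavandulyl]phenyllithium | C=C(C)[C@@H](CC=C(C)C)Cc1c(OCOC)c([Li])c(OCOC)cc1OCOC | intermediate
12 | {2,4,6-tris(methoxymethoxy)-3-[(2S)-lavandulyl]phenyl}{3-[(triisopropylsilyl)oxy]phenyl}methanimine | C=C(C)[C@@H](CC=C(C)C)Cc1c(OCOC)c(C(=N)c2cccc(O[Si](C(C)C)(C(C)C)C(C)C)c2)c(OCOC)cc1OCOC | intermediate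
13 | {2,4,6-trihydroxy-3-[(2S)-lavandulyl]phenyl}{3-[(triisopropylsilyl)oxy]phenyl}methanone | C=C(C)[C@@H](CC=C(C)C)Cc1c(O)c(C(=O)c2cccc(O[Si](C(C)C)(C(C)C)C(C)C)c2)c(O)cc1O | intermediate
14 | {2,6-dihydroxy-3-[(2S)-lavandulyl]-4-[(triisopropylsilyl)oxy]phenyl}{3-[(triisopropylsilyl)oxy]phenyl}methanone | C=C(C)[C@@H](CC=C(C)C)Cc1c(O)c(C(=O)c2cccc(O[Si](C(C)C)(C(C)C)C(C)C)c2)c(O)cc1O[Si](C(C)C)(C(C)C)C(C)C | intermediate
15 | ethyl 3-methylbut-2-enoate | CCOC(=O)C=C(C)C | starting material
16 | prenyl bromide, 1-bromo-3-methylbut-2-ene | CC(C)=CCBr | starting material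
17 | lithium 1-ethoxy-3-methylbuta-1,3-dien-1-olate (dienolate of 15) | CCOC(O[Li])=CC(C)=C | intermediate
18 | ethyl 5-methyl-2-(prop-1-en-2-yl)hex-4-enoate (racemic) | CCOC(=O)C(CC=C(C)C)C(C)=C | intermediate
19 | ethyl 5-methyl-2-(propan-2-ylidene)hex-4-enoate | CCOC(=O)C(CC=C(C)C)=C(C)C | intermediate
20 | 5-methyl-2-(propan-2-ylidene)hex-4-en-1-ol | OCC(CC=C(C)C)=C(C)C | intermediate
21 | {2-hydroxy-3-[(2S)-lavandulyl]-6-{[5-methyl-2-(propan-2-ylidene)hex-4-en-1-yl]oxy}-4-[(triisopropylsilyl)oxy]phenyl}{3-[(triisopropylsilyl)oxy]phenyl}methanone | C=C(C)[C@@H](CC=C(C)C)Cc1c(O)c(C(=O)c2cccc(O[Si](C(C)C)(C(C)C)C(C)C)c2)c(OCC(CC=C(C)C)=C(C)C)cc1O[Si](C(C)C)(C(C)C)C(C)C | intermediate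
22 | {2,4-dihydroxy-3-[(2S)-lavandulyl]-6-{[5-methyl-2-(propan-2-ylidene)hex-4-en-1-yl]oxy}phenyl}(3-hydroxyphenyl)methanone | C=C(C)[C@@H](CC=C(C)C)Cc1c(O)c(C(=O)c2cccc(O)c2)c(OCC(CC=C(C)C)=C(C)C)cc1O | intermediate
23 | {2,4-dihydroxy-3-[(2S)-lavandulyl]-5-(3-methylbut-2-en-1-yl)-6-{[5-methyl-2-(propan-2-ylidene)hex-4-en-1-yl]oxy}phenyl}(3-hydroxyphenyl)methanone | C=C(C)[C@@H](CC=C(C)C)Cc1c(O)c(C(=O)c2cccc(O)c2)c(OCC(CC=C(C)C)=C(C)C)c(CC=C(C)C)c1O | intermediate
24 | (6R)-6-(2,6-dimethyl-3-methylidenehept-5-en-2-yl)-3,5-dihydroxy-2-(3-hydroxybenzoyl)-6-(3-methylbut-2-en-1-yl)-4-[(2S)-lavandulyl]cyclohexa-2,4-dien-1-one | C=C(C)[C@@H](CC=C(C)C)CC1=C(O)[C@@](CC=C(C)C)(C(C)(C)C(=C)CC=C(C)C)C(=O)C(C(=O)c2cccc(O)c2)=C1O | intermediate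
25 | (1R,5R,7R)-4-hydroxy-3-(3-hydroxybenzoyl)-8,8-dimethyl-1,7-bis(3-methylbut-2-en-1-yl)-5-[(2S)-5-methyl-2-(prop-1-en-2-yl)hex-4-en-1-yl]bicyclo[3.3.1]non-3-ene-2,9-dione | C=C(C)[C@@H](CC=C(C)C)C[C@@]12C[C@@H](CC=C(C)C)C(C)(C)[C@@](CC=C(C)C)(C(=O)C(C(=O)c3cccc(O)c3)=C1O)C2=O | target

**Step count**

Total: 15 steps. Longest linear sequence: 10 steps (1 → 2 → 4 → 8 → 13 → 14 → 21 → 22 → 23 → 24 → 25; steps 1, 2, 4, 6, 7, 11, 12, 13, 14, 15).

**Steps most likely to fail**

Step 15 (proposed new method). Several processes can divert it: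
- electron transfer from the strongly stabilised enolate to ferrocenium may be too slow;
- the C5 radical may close 5-exo onto the C1 prenyl group (bicyclo[3.2.1] mode) or onto the prenyl arm of the lavandulyl chain instead of 6-endo onto C6;
- the tertiary C7 radical may be oxidised to the cation, or shift by a 1,5-hydrogen transfer from the lavandulyl methine, before the diene reduces it.

The fallback uses known chemistry, the reductive radical cyclisation of an α-iodo-1,3-dicarbonyl. It sets out from 24: N-iodosuccinimide (CH2Cl2, −20 °C) iodinates the enol carbon C5 and gives the C5 iodide F1. Slow addition of (Me3Si)3SiH with Et3B/air (toluene, 0 °C) abstracts the iodine, the same C5 radical closes ring B, and the C7 radical is reduced by the silane from the exo face. The sequence comes back at 25. No oxidant is present, so the C7 radical cannot be oxidised, and radical reduced before ring closure returns 24. The choice between 6-endo and 5-exo closure is intrinsic to the radical and is not changed by this fallback.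

Step 14. No facial control over C1 is built in, and the two epimers, whose stereocentres lie five bonds apart, may not separate. Ionisation of the allylic ether on the Lewis acid (1,3-shift or loss of the side chain) and a following Cope shift of the new chain from C1 to C5 are the chemical side paths, kept down by the mild catalyst and low temperature. The fallback sets out from 23: the rearrangement is run as in step 14 but the epimers are not separated. The mixture of 24 and its (6S) epimer F2 is taken through the anodic cyclisation of step 15. The two rigid bicycles, 25 and the (1S,5S,7S) diastereomer F3, now differ in the sense of the whole core next to the lavandulyl centre and are separated by chromatography. The sequence comes back at 25.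

Step 13. Possible failures are O-alkylation of the phenoxide, attack at the lavandulyl-bearing C5 with loss of aromaticity, and over-alkylation. The fallback sets out from 22: 3-chloro-3-methylbut-1-yne, CuCl2 (cat.), DBU, MeCN, 0 °C etherifies the most acidic hydroxyl (O9) to the propargyl ether F4. Semihydrogenation (H2, Pd/CaCO3 poisoned with Pb(OAc)2, quinoline, EtOAc) gives the 1,1-dimethylallyl ether F5. Warming in toluene (90 °C) sends it by Claisen rearrangement to the only free ortho carbon, C1, where it arrives as a prenyl group; the tertiary ether should rearrange well below the temperature at which the O2 ether moves. The sequence comes back at 23.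

**Further compounds**

F1 | step 15 | C5 iodide of 24: 6-(2,6-dimethyl-3-methylidenehept-5-en-2-yl)-5-hydroxy-4-(3-hydroxybenzoyl)-2-iodo-6-(3-methylbut-2-en-1-yl)-2-[(2S)-lavandulyl]cyclohex-4-ene-1,3-dione (quaternary carbon configured as in 24, both epimers at the iodinated carbon) | C=C(C)[C@@H](CC=C(C)C)CC1(I)C(=O)[C@@](CC=C(C)C)(C(C)(C)C(=C)CC=C(C)C)C(O)=C(C(=O)c2cccc(O)c2)C1=O
F2 | step 14 | (6S) epimer of 24 | C=C(C)[C@@H](CC=C(C)C)CC1=C(O)[C@](CC=C(C)C)(C(C)(C)C(=C)CC=C(C)C)C(=O)C(C(=O)c2cccc(O)c2)=C1O
F3 | step 14 | (1S,5S,7S) diastereomer of 25 with the (2S)-lavandulyl group | C=C(C)[C@@H](CC=C(C)C)C[C@]12C[C@H](CC=C(C)C)C(C)(C)[C@](CC=C(C)C)(C(=O)C(C(=O)c3cccc(O)c3)=C1O)C2=O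
F4 | step 13 | {2-hydroxy-3-[(2S)-lavandulyl]-4-[(2-methylbut-3-yn-2-yl)oxy]-6-{[5-methyl-2-(propan-2-ylidene)hex-4-en-1-yl]oxy}phenyl}(3-hydroxyphenyl)methanone | C=C(C)[C@@H](CC=C(C)C)Cc1c(O)c(C(=O)c2cccc(O)c2)c(OCC(CC=C(C)C)=C(C)C)cc1OC(C)(C)C#C
F5 | step 13 | {2-hydroxy-3-[(2S)-lavandulyl]-4-[(2-methylbut-3-en-2-yl)oxy]-6-{[5-methyl-2-(propan-2-ylidene)hex-4-en-1-yl]oxy}phenyl}(3-hydroxyphenyl)methanone | C=C(C)[C@@H](CC=C(C)C)Cc1c(O)c(C(=O)c2cccc(O)c2)c(OCC(CC=C(C)C)=C(C)C)cc1OC(C)(C)C=C
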